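**Retrosynthetic overview**
1. Target 14 comes from its tetradecamethyl ether 12 by global O-demethylation. No ring is built: all six benzene rings are bought.
2. 12 = pentamer phenol 10 + 5-bromo-1,2,3-trimethoxybenzene 11 (ring F) by Ullmann C–O coupling.
3. Each hindered phenol (7, 10) is unmasked from a 2,6-dimethoxybenzaldehyde by Dakin oxidation (CHO = masked OH).
4. Each aldehyde (5, 8) comes from Ullmann coupling of a hindered phenol with one bromo-aldehyde dimer 3, used twice.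
5. 3 = 4-bromo-2,6-dimethoxyphenol 1 + 4-fluoro-2,6-dimethoxybenzaldehyde 2 by SNAr. Order of joining: B–C block, then A + BC, then + DE, then + F.

Assumption: the target has no stereocentre and no stereoaxis, so "single enantiomer" needs no stereocontrol; 1, 2, 4 and 11 are taken as catalogue compounds. Rings are lettered A–F from the 2,4,6-trioxygenated end; each bridging O sits on the carbon flanked by two OR groups of the earlier ring and on the carbon flanked by two H of the later ring.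

**Step 1**
Reactants: 1 4-bromo-2,6-dimethoxyphenol; 2 4-fluoro-2,6-dimethoxybenzaldehyde
Product: 3 4-(4-bromo-2,6-dimethoxyphenoxy)-2,6-dimethoxybenzaldehyde (bromo-aldehyde dimer)
Conditions: K2CO3 (2 equiv), DMSO, 120 °C, Ar
Reagents that add atoms: none
Why: SNAr (addition–elimination) of the phenoxide of 1 at the C–F para to the formyl group, with the unactivated C–Br untouched so 1 cannot self-condense; no stereocentre is formed.

**Step 2**
Reactants: 4 2,4,6-trimethoxyphenol; 3 bromo-aldehyde dimer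
Product: 5 4-[2,6-dimethoxy-4-(2,4,6-trimethoxyphenoxy)phenoxy]-2,6-dimethoxybenzaldehyde (trimer aldehyde A–B–C)
Conditions: CuI (10 mol%), picolinic acid (20 mol%), K3PO4 (2 equiv), degassed DMSO, 90 °C, Ar
Reagents that add atoms: none
Why: Ullmann-type Cu-catalysed C–O coupling of a di-ortho-substituted phenol with an unhindered aryl bromide, tolerated by the non-enolisable aldehyde; no stereocentre is formed.

**Step 3**
Reactants: 5 trimer aldehyde
Product: 7 4-[2,6-dimethoxy-4-(2,4,6-trimethoxyphenoxy)phenoxy]-2,6-dimethoxyphenol (trimer phenol A–B–C–OH), via trimer aryl formate 6 (not isolated)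
Conditions: 30% H2O2, cat. H2SO4, MeOH–CH2Cl2, 0 °C to rt
Reagents that add atoms: hydrogen peroxide, OO
Why: acid-catalysed Dakin (Baeyer–Villiger-type) oxidation in which the electron-rich 2,6-dimethoxyaryl group migrates and the formate is methanolysed in the flask; no stereocentre is formed.

**Step 4**
Reactants: 7 trimer phenol; 3 bromo-aldehyde dimer
Product: 8 4-{4-[4-[2,6-dimethoxy-4-(2,4,6-trimethoxyphenoxy)phenoxy]-2,6-dimethoxyphenoxy]-2,6-dimethoxyphenoxy}-2,6-dimethoxybenzaldehyde (pentamer aldehyde A–B–C–D–E)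
Conditions: CuI (10 mol%), picolinic acid (20 mol%), K3PO4 (2 equiv), degassed DMSO, 90 °C, Ar
Reagents that add atoms: none
Why: the same Ullmann C–O coupling as step 2, joining the hindered phenol of ring C to the unhindered bromide of ring D; no stereocentre is formed.

**Step 5**
Reactants: 8 pentamer aldehyde
Product: 10 4-{4-[4-[2,6-dimethoxy-4-(2,4,6-trimethoxyphenoxy)phenoxy]-2,6-dimethoxyphenoxy]-2,6-dimethoxyphenoxy}-2,6-dimethoxyphenol (pentamer phenol A–B–C–D–E–OH), via pentamer aryl formate 9 (not isolated)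
Conditions: 30% H2O2, cat. H2SO4, MeOH–CH2Cl2, 0 °C to rt
Reagents that add atoms: hydrogen peroxide, OO
Why: the same Dakin oxidation as step 3 converts the formyl group of ring E into the hindered phenol; no stereocentre is formed.

**Step 6**
Reactants: 10 pentamer phenol; 11 5-bromo-1,2,3-trimethoxybenzene
Product: 12 5-{4-[4-[4-[2,6-dimethoxy-4-(2,4,6-trimethoxyphenoxy)phenoxy]-2,6-dimethoxyphenoxy]-2,6-dimethoxyphenoxy]-2,6-dimethoxyphenoxy}-1,2,3-trimethoxybenzene (tetradeca-O-methyl ether of the target)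
Conditions: 11 (2 equiv), CuI (20 mol%), picolinic acid (40 mol%), K3PO4 (2 equiv), degassed DMSO, 100 °C, Ar
Reagents that add atoms: none
Why: Ullmann C–O coupling of the hindered phenol with an excess of the cheap unhindered bromide installs ring F; no stereocentre is formed.

**Step 7**
Reactants: 12 tetradeca-O-methyl ether
Product: 14 5-{4-[4-[4-[2,6-dihydroxy-4-(2,4,6-trihydroxyphenoxy)phenoxy]-2,6-dihydroxyphenoxy]-2,6-dihydroxyphenoxy]-2,6-dihydroxyphenoxy}benzene-1,2,3-triol (target), via tetradecakis(dibromoboryl) ether 13 (not isolated)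
Conditions: BBr3 (3 equiv per OMe), CH2Cl2, −78 °C to rt; then H2O, 0 °C; Ar throughout
Reagents that add atoms: none
Why: Lewis-acid ether cleavage in which BBr3 removes all fourteen methyl groups as MeBr while the diaryl ether bonds stay intact, and hydrolysis frees the phenols; no stereocentre is formed.

**Compound list**
1 | 4-bromo-2,6-dimethoxyphenol | COc1cc(Br)cc(OC)c1O | starting material
2 | 4-fluoro-2,6-dimethoxybenzaldehyde | COc1cc(F)cc(OC)c1C=O | starting material
3 | 4-(4-bromo-2,6-dimethoxyphenoxy)-2,6-dimethoxybenzaldehyde | COc1cc(Br)cc(OC)c1Oc1cc(OC)c(C=O)c(OC)c1 | intermediate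
4 | 2,4,6-trimethoxyphenol | COc1cc(OC)c(O)c(OC)c1 | starting material
5 | trimer aldehyde, 4-[2,6-dimethoxy-4-(2,4,6-trimethoxyphenoxy)phenoxy]-2,6-dimethoxybenzaldehyde | COc1cc(OC)c(Oc2cc(OC)c(Oc3cc(OC)c(C=O)c(OC)c3)c(OC)c2)c(OC)c1 | intermediate
6 | trimer aryl formate, 4-[2,6-dimethoxy-4-(2,4,6-trimethoxyphenoxy)phenoxy]-2,6-dimethoxyphenyl formate | COc1cc(OC)c(Oc2cc(OC)c(Oc3cc(OC)c(OC=O)c(OC)c3)c(OC)c2)c(OC)c1 | intermediate (not isolated)
7 | trimer phenol, 4-[2,6-dimethoxy-4-(2,4,6-trimethoxyphenoxy)phenoxy]-2,6-dimethoxyphenol | COc1cc(OC)c(Oc2cc(OC)c(Oc3cc(OC)c(O)c(OC)c3)c(OC)c2)c(OC)c1 | intermediate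
8 | pentamer aldehyde (rings A–E, CHO on ring E between its two OMe) | COc1cc(OC)c(Oc2cc(OC)c(Oc3cc(OC)c(Oc4cc(OC)c(Oc5cc(OC)c(C=O)c(OC)c5)c(OC)c4)c(OC)c3)c(OC)c2)c(OC)c1 | intermediate
9 | pentamer aryl formate (OCHO in place of CHO of 8) | COc1cc(OC)c(Oc2cc(OC)c(Oc3cc(OC)c(Oc4cc(OC)c(Oc5cc(OC)c(OC=O)c(OC)c5)c(OC)c4)c(OC)c3)c(OC)c2)c(OC)c1 | intermediate (not isolated)
10 | pentamer phenol (OH in place of CHO of 8) | COc1cc(OC)c(Oc2cc(OC)c(Oc3cc(OC)c(Oc4cc(OC)c(Oc5cc(OC)c(O)c(OC)c5)c(OC)c4)c(OC)c3)c(OC)c2)c(OC)c1 | intermediate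
11 | 5-bromo-1,2,3-trimethoxybenzene | COc1cc(Br)cc(OC)c1OC | starting material
12 | tetradeca-O-methyl ether of the target | COc1cc(OC)c(Oc2cc(OC)c(Oc3cc(OC)c(Oc4cc(OC)c(Oc5cc(OC)c(Oc6cc(OC)c(OC)c(OC)c6)c(OC)c5)c(OC)c4)c(OC)c3)c(OC)c2)c(OC)c1 | intermediate
13 | tetradecakis(dibromoboryl) ether of the target (idealised: every OMe of 12 replaced by OBBr2) | BrB(Br)Oc1cc(OB(Br)Br)c(Oc2cc(OB(Br)Br)c(Oc3cc(OB(Br)Br)c(Oc4cc(OB(Br)Br)c(Oc5cc(OB(Br)Br)c(Oc6cc(OB(Br)Br)c(OB(Br)Br)c(OB(Br)Br)c6)c(OB(Br)Br)c5)c(OB(Br)Br)c4)c(OB(Br)Br)c3)c(OB(Br)Br)c2)c(OB(Br)Br)c1 | intermediate (not isolated)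
14 | CNP0187343.0, achiral linear hexamer | Oc1cc(O)c(Oc2cc(O)c(Oc3cc(O)c(Oc4cc(O)c(Oc5cc(O)c(Oc6cc(O)c(O)c(O)c6)c(O)c5)c(O)c4)c(O)c3)c(O)c2)c(O)c1 | target

**Totals**
Total step count: 7. Longest linear sequence: 7 (1 → 3 → 5 → 7 → 8 → 10 → 12 → 14; dimer 3 enters twice).

**Three steps most likely to fail**

Step 1 (SNAr of a di-ortho-substituted phenoxide on a fluoride activated only by a push-pull aldehyde). The fallback masks the phenol as a benzyl ether and forms the first diaryl ether by oxidative coupling. It sets out from 1 and comes back at 7, and again at 10.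
- 1 is O-benzylated (BnBr, K2CO3, DMF) to 2-(benzyloxy)-5-bromo-1,3-dimethoxybenzene F1.
- F1 is borylated (B2(OH)4, XPhos Pd G2 cat., KOAc, EtOH, 80 °C) to [4-(benzyloxy)-3,5-dimethoxyphenyl]boronic acid F2.
- F2 and a second portion of 1 are joined by Chan–Lam coupling (Cu(OAc)2, pyridine, 4 Å MS, CH2Cl2, air, rt), which leaves the aryl bromide alone, to give 2-(benzyloxy)-5-(4-bromo-2,6-dimethoxyphenoxy)-1,3-dimethoxybenzene F3.
- F3 replaces 3: Ullmann coupling with 4 (step 2 conditions) gives the trimer benzyl ether F4, and hydrogenolysis (H2, Pd/C, EtOAc–MeOH) returns to 7.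
- Ullmann coupling of 7 with F3 gives the pentamer benzyl ether F5, and hydrogenolysis returns to 10.

Step 4 (Cu coupling of two advanced fragments; low conversion or aryloxide exchange at the aldehyde ring). The fallback drops the copper coupling and grows the chain one ring at a time with the chemistry of steps 1 and 3. It sets out from 7 and comes back at 8.
- SNAr of 7 on 2 (K2CO3, DMSO, 120 °C) gives the tetramer aldehyde F6.
- Dakin oxidation (H2O2, cat. H2SO4, MeOH–CH2Cl2) passes through the tetramer aryl formate F7 to the tetramer phenol F8.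
- A second SNAr of F8 on 2 gives 8.

Step 7 (fourteen-fold demethylation; incomplete cleavage and an air-sensitive, hard-to-purify polyphenol). The fallback isolates the product as a stable ester instead of as the free phenol. It sets out from 12 and comes back at 14.
- The crude BBr3 product is acetylated at once (Ac2O, pyridine, DMAP) to the tetradecaacetate F9, which is purified on silica; under-demethylated material is separated and recycled.
- F9 is deacetylated by acid methanolysis (cat. AcCl in MeOH, rt, Ar) to 14.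

**Further compounds**
F1 | step 1 | 2-(benzyloxy)-5-bromo-1,3-dimethoxybenzene | COc1cc(Br)cc(OC)c1OCc1ccccc1
F2 | step 1 | [4-(benzyloxy)-3,5-dimethoxyphenyl]boronic acid | COc1cc(B(O)O)cc(OC)c1OCc1ccccc1
F3 | step 1 | 2-(benzyloxy)-5-(4-bromo-2,6-dimethoxyphenoxy)-1,3-dimethoxybenzene | COc1cc(Br)cc(OC)c1Oc1cc(OC)c(OCc2ccccc2)c(OC)c1
F4 | step 1 | trimer benzyl ether (OBn in place of OH of 7) | COc1cc(OC)c(Oc2cc(OC)c(Oc3cc(OC)c(OCc4ccccc4)c(OC)c3)c(OC)c2)c(OC)c1
F5 | step 1 | pentamer benzyl ether (OBn in place of OH of 10) | COc1cc(OC)c(Oc2cc(OC)c(Oc3cc(OC)c(Oc4cc(OC)c(Oc5cc(OC)c(OCc6ccccc6)c(OC)c5)c(OC)c4)c(OC)c3)c(OC)c2)c(OC)c1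
F6 | step 4 | tetramer aldehyde (rings A–D, CHO on ring D between its two OMe) | COc1cc(OC)c(Oc2cc(OC)c(Oc3cc(OC)c(Oc4cc(OC)c(C=O)c(OC)c4)c(OC)c3)c(OC)c2)c(OC)c1
F7 | step 4 | tetramer aryl formate (OCHO in place of CHO of F6) | COc1cc(OC)c(Oc2cc(OC)c(Oc3cc(OC)c(Oc4cc(OC)c(OC=O)c(OC)c4)c(OC)c3)c(OC)c2)c(OC)c1
F8 | step 4 | tetramer phenol (OH in place of CHO of F6) | COc1cc(OC)c(Oc2cc(OC)c(Oc3cc(OC)c(Oc4cc(OC)c(O)c(OC)c4)c(OC)c3)c(OC)c2)c(OC)c1
F9 | step 7 | tetradecaacetate of the target | CC(=O)Oc1cc(OC(C)=O)c(Oc2cc(OC(C)=O)c(Oc3cc(OC(C)=O)c(Oc4cc(OC(C)=O)c(Oc5cc(OC(C)=O)c(Oc6cc(OC(C)=O)c(OC(C)=O)c(OC(C)=O)c6)c(OC(C)=O)c5)c(OC(C)=O)c4)c(OC(C)=O)c3)c(OC(C)=O)c2)c(OC(C)=O)c1
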